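**Structural features**

The target is built from two benzene rings joined only through a benzylic ester, C6–CH2–O–C(=O). Ring A is a 2-hydroxy-4-methoxy-3,6-dimethylbenzoyl group. Ring B is fused to a γ-lactol (a 3-hydroxyphthalide; phthalide numbering: C1 lactone carbonyl, O2, C3 lactol carbon, C3a, C4 to C7, C7a). Ring B carries H at C4, OMe at C5, the CH2O–acyl arm at C6 and a free OH at C7 next to the lactone carbonyl. C3 is the only stereocentre; it is R (ring O > OH > C3a > H) and has no stereocentre beside it. It inverts by ring–chain tautomerism with the 2-formylbenzoic acid, so it cannot be carried through a synthesis. The fragile groups are the lactol (alcohols and amines turn it into pseudo-esters and aminals, base opens it), the o-hydroxybenzyl ester (a C7 phenoxide can expel the carboxylate through an o-quinone methide) and the free salicylic-type acid of ring A (decarboxylation on warming). The real difficulty is ring B: five different substituents in a fixed order, with three carbon substituents at the acid, aldehyde and alcohol levels that must be released one at a time, and a final stereocentre that only the solid state can hold. The key step uses the pattern carboxyl carbon on C7a, oxygen on C7 and C5, formyl-level carbon on C3a: this is a 4-oxy-2-pyrone-5-carboxylate with a masked formyl group on pyrone C6, in which the lactone CO2 unit is exchanged for C4 and C5 of ring B.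

**Logic of the disconnections**

19 to 18: no skeletal bond is cut; only the configuration at C3 is given up, because the C3–O2 bond opens and closes in solution. All earlier chemistry can then be run without stereocontrol. The last step must turn racemic 18 into the (R) solid without any reagent that leaves atoms, and 19 must be kept as a solid.

18 to 16 (through 17): the lactol C3–O2 bond and the O–allyl bond of the C1 carboxyl are cut. The lactol is only the closed form of 17, and an allyl ester is the one carboxyl mask that can be removed without base, strong acid or attack at an acyl carbon. This keeps the lactol out of every earlier step. The deallylation must be amine-free and must spare the benzylic ester and the aldehyde.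

16 to 12 and 15: the benzylic CH2–O bond of the inter-ring ester is cut. It is the only link between the rings, and forming the alkyl–oxygen bond avoids the blocked acyl carbon of 15. The route becomes convergent with two fragments of similar size. The primary benzylic alcohol of 12 must be activated while two free phenols and an aldehyde are present, and the carboxylate must win over the phenols.

15 to 14 to 13: the O4–CH3 bond is cut and the methyl ester is restored. 13 is commercial and its two hydroxyls differ because one is chelated to the ester. The forward steps must methylate O4 only and must cleave the ester at the methyl carbon, not at the hindered acyl carbon.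

12 to 10 (through 11): the C6–CH2OH bond is cut, with formaldehyde as the one-carbon piece. C6 is the only free position ortho to the C7 phenol. Ring B is reduced to a tetrasubstituted benzene in which acid, aldehyde and phenol are already distinct. The substitution must go to C6 and not to C4, which is electronically competitive, so it must be delivered through the phenol oxygen; the ring is deactivated and reactivity is the demand.

10 to 9: no skeletal bond is cut; the MOM ether on O7 and the dimethyl acetal on the formyl carbon are put back. Both are needed during the cycloaddition and both fall to the same dilute acid. The hydrolysis must leave the allyl ester alone.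

9 to 5 and 6 (through 8 and 7): the C3a–C4 and C5–C6 bonds are cut. This removes a two-carbon unit that carries the C5 methoxyl and leaves a four-carbon diene with the other three substituents, which becomes a 2-pyrone when CO2 is added back. An aromatic ring is traded for a monocyclic heterocycle and a C2 commodity, and regiochemistry becomes a matter of polarity. 5 is a donor-substituted, hindered diene, so heat and excess 6 are needed and every protecting group must stand neutral heating.

5 to 4 to 2 and 3: the O4–CH2 bond of the MOM ether is cut, then the pyrone C4–C5 bond and the lactone O1–C2 bond. A 4-hydroxy-2-pyrone-5-carboxylate is the adduct of a β-keto ester and a malonyl unit, so all six ring atoms and three substituents come from two acyclic pieces. The acetal must survive the hydrogen chloride set free, and alkylation must go to O4.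

2 to 1: only the ester alkyl group is exchanged. Allyl is needed for the final release and 1 is sold as the methyl ester. The exchange must run without acid so that the acetal is kept.

**Other disconnections considered**

Alternative 1: The cut runs through C3a–C3 and C3–O2, so the lactone carbon is added last to a bought benzoic acid. Forward, 2,4-dimethoxy-3-methylbenzoic acid A2 would be heated with dibromomethane A3 under divalent palladium catalysis. Carboxylate-directed palladation of the only ortho C–H bond, alkylation and displacement of the second bromide by the carboxylate would give 5,7-dimethoxy-6-methylisobenzofuran-1(3H)-one A1.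
- In favour: ring B is bought, the C6 carbon is present from the start, the site of C–H activation is unambiguous, and the bicyclic core is reached in one step. Up to that point this is better than the chosen plan in step count.
- Against: A1 is at the wrong oxidation level at two benzylic carbons. C3 must be raised from CH2 to the lactol level and the C6 methyl must be oxygenated. Both changes would rest on radical halogenation, which cannot easily tell the two sites apart and competes with ring halogenation at C4. The two methyl ethers must then be told apart, which chelation at C7 makes plausible.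
- Comparison: a high-temperature metalation and alkylation stands against a thermal pericyclic step. Neither sets a stereocentre and both plans must settle C3 at the end in the same way, so they are equal there. The chosen plan is longer to the aromatic core but brings C3 in at the formyl level and keeps the three carbon substituents distinct, which removes the late, unselective oxidations. Alternative 1 is the better plan for the C6 carbon, which the chosen route adds late in step 6.

Alternative 2: The cut is the C7a–C3a bond of ring B. Forward, 6-(5,5-dimethoxy-2,4-dioxopentyl)-2,2-dimethyl-4H-1,3-dioxin-4-one A5 would fold under mild base by aldol addition of the dioxinone α-carbon to the ketone beside the acetal, and dehydration would give 5-(dimethoxymethyl)-7-hydroxy-2,2-dimethyl-4H-1,3-benzodioxin-4-one A4.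
- In favour: ambient temperature, no gas evolution, and regiochemistry fixed by the chain. The acetonide masks the C7 oxygen and the carboxyl together, and an allyl alkoxide could open it directly to an allyl ester with a free C7 phenol. The C5 oxygen emerges free for methylation. The acetal could be kept through the hydroxymethylation, so C6 would be more nucleophilic than in 10. On mildness, protecting-group economy and nucleophilicity at C6 this alternative is the better one.
- Against: A5 needs two enolate acylations with strong base at low temperature, exists as a mixture of enol tautomers, and can close through oxygen to a pyranone. The C5 methoxyl costs a separate methylation, and C6 still arrives as C–H.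
- Comparison: the step count to the phenol stage is about equal. The mechanism is an ionic aldol condensation against a pericyclic cascade. The chosen plan is preferred for its robust, cheap building blocks and the absence of polyketone handling, but alternative 2 is a realistic equal.

Alternative 3: The cut is through C4–C3a and C7–C7a. Forward, 1,1-bis(trimethylsilyloxy)-2-{[tert-butyl(dimethyl)silyl]oxymethyl}-3-methoxybuta-1,3-diene A7 and allyl 4,4-diethoxybut-2-ynoate A8 would combine in a normal-demand [4+2] addition, the CH2 terminus of A7 bonding to the β-carbon of A8. Loss of silanol would give allyl 3-{[tert-butyl(dimethyl)silyl]oxymethyl}-6-(diethoxymethyl)-2-hydroxy-4-methoxybenzoate A6.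
- In favour: all five substituents of ring B, including the C6 CH2–O carbon, are in place at the moment of aromatisation, the C7 hydroxyl is free and the C5 methoxyl is present. No electrophilic substitution on a deactivated ring is needed. This is better than the chosen plan, whose step 6 is one of its weak points.
- Against: A7 is a tetrasubstituted, moisture-sensitive bis-silyl ketene acetal that needs several steps. Its precursors are open to retro-aldol cleavage and β-elimination, and its 2-substituent crowds the terminus that must bond to the ester-bearing alkyne carbon. Silyl ether, diethyl acetal and allyl ester must then be released in order.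
- Comparison: alternative 3 is shorter after the key step and longer before it, so the overall length is similar. Regiocontrol is of the same kind in both plans (matched polarity), so they are equal there. The chosen plan uses sturdier, commercial partners.

Key step: step 4

Assumption: C3 of a 3-hydroxyphthalide inverts in solution through the ring-opened 2-formylbenzoic acid, so the (3R) configuration is set in the last step under crystallisation control and is taken to hold only in the solid.

Step 1
Reactants: 1 methyl 4,4-dimethoxy-3-oxobutanoate
Product: 2 allyl 4,4-dimethoxy-3-oxobutanoate
Conditions: allyl alcohol (5 equiv), DMAP (0.1 equiv), toluene, 110 °C, MeOH distilled off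
Reagents that add atoms: allyl alcohol, C=CCO
Why: DMAP-catalysed transesterification of a β-keto ester proceeds at the keto-ester carbonyl only and is driven by removal of methanol. No acid is present, so the dimethyl acetal should be untouched.

Step 2
Reactants: 2 allyl 4,4-dimethoxy-3-oxobutanoate; 3 malonyl dichloride
Product: 4 allyl 6-(dimethoxymethyl)-4-hydroxy-2-oxo-2H-pyran-5-carboxylate
Conditions: CH2Cl2, 0 °C to 40 °C, N2 sweep; NaHCO3 extraction, then citric acid
Reagents that add atoms: none
Why: Condensation of a β-keto ester with malonyl dichloride is the established route to 4-hydroxy-6-alkyl-2-pyrone-5-carboxylates: C-acylation at the active methylene, then lactonisation of the ketone enol onto the second acyl chloride. The acetal sits on a carbonyl-bearing carbon, where oxocarbenium formation is disfavoured, and the hydrogen chloride is swept out as it forms.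

Step 3
Reactants: 4 allyl 6-(dimethoxymethyl)-4-hydroxy-2-oxo-2H-pyran-5-carboxylate
Product: 5 allyl 6-(dimethoxymethyl)-4-(methoxymethoxy)-2-oxo-2H-pyran-5-carboxylate
Conditions: MOMCl (1.3 equiv), iPr2NEt (1.5 equiv), CH2Cl2, 0 °C to rt
Reagents that add atoms: chloromethyl methyl ether, COCCl
Why: The pyrone hydroxyl is a vinylogous carboxylic acid, and its ammonium salt should be alkylated at O4 by the hard chloromethyl ether (Williamson-type O-alkylation). The basic medium protects the acetal.

Step 4
Reactants: 5 allyl 6-(dimethoxymethyl)-4-(methoxymethoxy)-2-oxo-2H-pyran-5-carboxylate; 6 1,1-dimethoxyethene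
Product: 9 allyl 2-(dimethoxymethyl)-4-methoxy-6-(methoxymethoxy)benzoate, via bridged lactone cycloadduct 7 (not isolated), via dimethoxycyclohexadiene ester 8 (not isolated)
Conditions: 6 (4 equiv), K2CO3 (trace), toluene, sealed tube, 110 to 130 °C
Reagents that add atoms: none
Why: The electron-poor pyrone 5 reacts through C3=C4–C5=C6 as the 4π partner and the electron-rich alkene 6 as the 2π partner in an inverse-demand Diels–Alder reaction, probably asynchronous, with the CH2 terminus of 6 bonding first to pyrone C6 and the resulting ester- and lactone-stabilised enolate closing from pyrone C3 onto the dimethoxycarbenium carbon. The closest known reaction type is the cycloaddition of 2-pyrone-5-carboxylates and 2-pyrone-3-carboxylates with ketene acetals, which ends in alkoxybenzoates after loss of CO2 and alcohol. The only ring closed is the six-membered carbocycle that becomes ring B, formed by intermolecular [4+2] cycloaddition to the bridged lactone 7 (C3a–C4 and C5–C6 bonds in phthalide numbering); retro-[4+2] loss of CO2 should then give 8, and 1,2-elimination of methanol across the C(OMe)2–CH2 unit aromatises it to 9. No stereocentre survives, because the two bridgehead centres of racemic 7 are erased on aromatisation. The selectivity needed is regiochemical and rests on matched polarisation: pyrone C6 is β to the C5 ester and the vinylogous terminus of the lactone carbonyl, while the C4 oxygen donates only towards C3, so the nucleophilic carbon of 6 should go to C6 and the methoxyl should end on C5 of ring B, para to the ester. The elimination can keep only one methoxyl on that carbon, so no separate methylation is needed. The trace of K2CO3 keeps 6 from acid-induced polymerisation, and the MOM ether, the acetal and the allyl ester should be inert to neutral heating in this range.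

Step 5
Reactants: 9 allyl 2-(dimethoxymethyl)-4-methoxy-6-(methoxymethoxy)benzoate
Product: 10 allyl 2-formyl-6-hydroxy-4-methoxybenzoate
Conditions: 1 M HCl, THF, 40 °C
Reagents that add atoms: water, O
Why: Dilute aqueous acid hydrolyses the aryl MOM ether and the dimethyl acetal in one operation (acetal hydrolysis). The 2,6-disubstituted allyl benzoate is inert to it, and water should capture the oxocarbenium ion faster than the neighbouring ester carbonyl can.

Step 6
Reactants: 10 allyl 2-formyl-6-hydroxy-4-methoxybenzoate
Product: 12 allyl 6-formyl-2-hydroxy-3-(hydroxymethyl)-4-methoxybenzoate, via benzodioxaborin 11 (not isolated)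
Conditions: PhB(OH)2 (1.2 equiv), (CH2O)n (3 equiv), EtCO2H (0.3 equiv), toluene, 100 °C, Dean–Stark; then 2,2-dimethylpropane-1,3-diol, THF, rt
Reagents that add atoms: paraformaldehyde (as formaldehyde), C=O
Why: In the boron-templated ortho-hydroxymethylation of phenols the aryloxyboron species delivers formaldehyde intramolecularly to a position ortho to the phenol, and C6 is the only free one, so C4 cannot compete. Exchange of the cyclic boronate 11 with the 1,3-diol should release the hydroxymethyl phenol without any oxidant that could touch the aldehyde.

Step 7
Reactants: 13 methyl 2,4-dihydroxy-3,6-dimethylbenzoate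
Product: 14 methyl 2-hydroxy-4-methoxy-3,6-dimethylbenzoate
Conditions: MeI (1.1 equiv), K2CO3 (1.2 equiv), acetone, 56 °C
Reagents that add atoms: iodomethane, CI
Why: Williamson methylation should take place at the 4-hydroxyl only, because the 2-hydroxyl is held in a hydrogen bond to the ester carbonyl and is the weaker nucleophile.

Step 8
Reactants: 14 methyl 2-hydroxy-4-methoxy-3,6-dimethylbenzoate
Product: 15 2-hydroxy-4-methoxy-3,6-dimethylbenzoic acid
Conditions: NaSEt (3 equiv), DMF, 80 °C; then cold 1 M HCl to pH 2
Reagents that add atoms: none
Why: Thiolate dealkylation attacks the ester methyl group (SN2 at carbon) and so bypasses the acyl carbon that the two ortho substituents block. The aryl methyl ether needs a much higher temperature, and cold acidification avoids decarboxylation of the free acid.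

Step 9
Reactants: 12 allyl 6-formyl-2-hydroxy-3-(hydroxymethyl)-4-methoxybenzoate; 15 2-hydroxy-4-methoxy-3,6-dimethylbenzoic acid
Product: 16 allyl 6-formyl-2-hydroxy-3-{[(2-hydroxy-4-methoxy-3,6-dimethylbenzoyl)oxy]methyl}-4-methoxybenzoate
Conditions: PPh3 (1.3 equiv), DIAD (1.3 equiv), THF, 0 °C to rt, DIAD added last
Reagents that add atoms: none
Why: In the Mitsunobu esterification the benzylic alcohol is activated as its oxyphosphonium ion and displaced by the carboxylate, which is far more acidic than either chelated phenol; chemoselective Mitsunobu esterification of phenolic acids with hydroxybenzyl alcohols is a known reaction type. Attack by carboxylate oxygen is insensitive to the ortho substituents of 15, and any o-quinone methide formed from the activated alcohol should be captured by the same acid to give the same ester.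

Step 10
Reactants: 16 allyl 6-formyl-2-hydroxy-3-{[(2-hydroxy-4-methoxy-3,6-dimethylbenzoyl)oxy]methyl}-4-methoxybenzoate
Product: 18 racemic [(3RS)-3,7-dihydroxy-5-methoxy-1-oxo-1,3-dihydroisobenzofuran-6-yl]methyl 2-hydroxy-4-methoxy-3,6-dimethylbenzoate, via ring-opened formylbenzoic acid 17 (not isolated)
Conditions: Pd(PPh3)4 (5 mol%), p-TolSO2H (1.2 equiv), CH2Cl2, rt
Reagents that add atoms: none
Why: Tsuji–Trost deallylation by zerovalent palladium with a sulfinic acid as allyl acceptor is amine-free and mildly acidic, so no aminal forms at the aldehyde and no phenoxide is generated that could expel the benzylic carboxylate. The freed acid 17 should close onto the ortho aldehyde (5-exo-trig) to the lactol, which forms as a racemate because nothing biases the two faces of the aldehyde.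

Step 11
Reactants: 18 racemic [(3RS)-3,7-dihydroxy-5-methoxy-1-oxo-1,3-dihydroisobenzofuran-6-yl]methyl 2-hydroxy-4-methoxy-3,6-dimethylbenzoate
Product: 19 [(3R)-3,7-dihydroxy-5-methoxy-1-oxo-1,3-dihydroisobenzofuran-6-yl]methyl 2-hydroxy-4-methoxy-3,6-dimethylbenzoate
Conditions: slurry in MeCN–toluene, Et3N (2 mol%), glass beads, 20 °C, seeded with 19; filtered and dried cold
Reagents that add atoms: none
Why: Proposed new method: C3 of 18 inverts in solution through ring-opened 17 under the trace of base, so if 18 crystallises as a conglomerate, seeding with (R) crystals (from a small sample resolved on a chiral stationary phase) and grinding the slurry should funnel all of the solid into the (R) form 19, whose lattice then holds the configuration; the closest known reaction type is attrition-enhanced deracemisation (Viedma ripening) and crystallisation-induced asymmetric transformation of compounds that racemise in solution by reversible ring opening or enolisation, which has not been shown for 3-hydroxyphthalides.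

Compound list
1 | methyl 4,4-dimethoxy-3-oxobutanoate | COC(OC)C(=O)CC(=O)OC | starting material
2 | allyl 4,4-dimethoxy-3-oxobutanoate | COC(OC)C(=O)CC(=O)OCC=C | intermediate
3 | malonyl dichloride | O=C(Cl)CC(Cl)=O | starting material
4 | allyl 6-(dimethoxymethyl)-4-hydroxy-2-oxo-2H-pyran-5-carboxylate | OC1=CC(=O)OC(C(OC)OC)=C1C(=O)OCC=C | intermediate
5 | allyl 6-(dimethoxymethyl)-4-(methoxymethoxy)-2-oxo-2H-pyran-5-carboxylate | COCOC1=CC(=O)OC(C(OC)OC)=C1C(=O)OCC=C | intermediate
6 | 1,1-dimethoxyethene | C=C(OC)OC | starting material
7 | allyl 1-(dimethoxymethyl)-8,8-dimethoxy-5-(methoxymethoxy)-3-oxo-2-oxabicyclo[2.2.2]oct-5-ene-6-carboxylate (racemic, not isolated) | O=C1OC2(C(OC)OC)CC(OC)(OC)C1C(OCOC)=C2C(=O)OCC=C | intermediate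
8 | allyl 2-(dimethoxymethyl)-4,4-dimethoxy-6-(methoxymethoxy)cyclohexa-1,5-diene-1-carboxylate (not isolated) | COCOC1=CC(OC)(OC)CC(C(OC)OC)=C1C(=O)OCC=C | intermediate
9 | allyl 2-(dimethoxymethyl)-4-methoxy-6-(methoxymethoxy)benzoate | COCOc1cc(OC)cc(C(OC)OC)c1C(=O)OCC=C | intermediate
10 | allyl 2-formyl-6-hydroxy-4-methoxybenzoate | O=Cc1cc(OC)cc(O)c1C(=O)OCC=C | intermediate
11 | allyl 7-formyl-5-methoxy-2-phenyl-4H-1,3,2-benzodioxaborinine-8-carboxylate (not isolated) | O=Cc1cc(OC)c2COB(c3ccccc3)Oc2c1C(=O)OCC=C | intermediate
12 | allyl 6-formyl-2-hydroxy-3-(hydroxymethyl)-4-methoxybenzoate | O=Cc1cc(OC)c(CO)c(O)c1C(=O)OCC=C | intermediate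
13 | methyl 2,4-dihydroxy-3,6-dimethylbenzoate | COC(=O)c1c(C)cc(O)c(C)c1O | starting material
14 | methyl 2-hydroxy-4-methoxy-3,6-dimethylbenzoate | COC(=O)c1c(C)cc(OC)c(C)c1O | intermediate
15 | 2-hydroxy-4-methoxy-3,6-dimethylbenzoic acid | COc1cc(C)c(C(=O)O)c(O)c1C | intermediate
16 | allyl 6-formyl-2-hydroxy-3-{[(2-hydroxy-4-methoxy-3,6-dimethylbenzoyl)oxy]methyl}-4-methoxybenzoate | COc1cc(C)c(C(=O)OCc2c(OC)cc(C=O)c(C(=O)OCC=C)c2O)c(O)c1C | intermediate
17 | 6-formyl-2-hydroxy-3-{[(2-hydroxy-4-methoxy-3,6-dimethylbenzoyl)oxy]methyl}-4-methoxybenzoic acid (not isolated) | COc1cc(C)c(C(=O)OCc2c(OC)cc(C=O)c(C(=O)O)c2O)c(O)c1C | intermediate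
18 | racemic [(3RS)-3,7-dihydroxy-5-methoxy-1-oxo-1,3-dihydroisobenzofuran-6-yl]methyl 2-hydroxy-4-methoxy-3,6-dimethylbenzoate | COc1cc(C)c(C(=O)OCc2c(OC)cc3c(c2O)C(=O)OC3O)c(O)c1C | intermediate
19 | [(3R)-3,7-dihydroxy-5-methoxy-1-oxo-1,3-dihydroisobenzofuran-6-yl]methyl 2-hydroxy-4-methoxy-3,6-dimethylbenzoate | COc1cc(C)c(C(=O)OCc2c(OC)cc3c(c2O)C(=O)O[C@H]3O)c(O)c1C | target

Total step count: 11. Longest linear sequence: 9 steps (steps 1 to 6 and 9 to 11, from 1); the ring A branch (steps 7 and 8) joins at step 9.

Least certain steps

Step 11 (bears the label "Proposed new method:"). The most likely failure is that the racemate crystallises as a racemic compound and not as a conglomerate, so grinding and seeding cannot enrich either hand; a second risk is slow erosion of the benzylic ester by the base during a long slurry. Fallback with known chemistry: setting out from 18, the enantiomers would be separated by preparative chromatography on an immobilised polysaccharide carbamate chiral stationary phase with a neutral aprotic eluent below ambient temperature. The (R) fractions would be evaporated cold and kept as a solid, which comes back to the route at 19 and also supplies seed crystals. No new compound is made on this way (F0).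

Step 4 (key step). The most likely failure is lack of cycloaddition below the temperature at which 6 oligomerises, because the 4-alkoxy group raises the diene LUMO and the acetal crowds pyrone C6. Two further risks are opening of the first-formed zwitterion at the O1–C6 bond in place of closure to 7, and loss of 6 to the methanol released. Fallback: setting out from 4, the donor ether is replaced by an acceptor-type enol ester.
- Pivaloyl chloride and Et3N in CH2Cl2 should give allyl 6-(dimethoxymethyl)-4-[(2,2-dimethylpropanoyl)oxy]-2-oxo-2H-pyran-5-carboxylate F1, a more electron-poor diene.
- Cycloaddition of F1 with 6 and loss of CO2 and methanol should give allyl 2-(dimethoxymethyl)-6-[(2,2-dimethylpropanoyl)oxy]-4-methoxybenzoate F2.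
- Dilute HCl in THF would free the aldehyde to allyl 2-[(2,2-dimethylpropanoyl)oxy]-6-formyl-4-methoxybenzoate F3.
- K2CO3 in allyl alcohol would pass the pivaloyl group to the solvent without scrambling the allyl ester, which comes back to the route at 10.

Step 6. The most likely failure is stalling of the electrophilic substitution, because C6 lies para to the formyl-bearing carbon and on a salicylate ring; long heating could instead lead to condensation of the aldehyde with formaldehyde. Fallback: setting out from 9, the carbon–carbon bond is formed while the aldehyde is still masked.
- Camphorsulfonic acid in dry methanol would remove the MOM group only and give allyl 2-(dimethoxymethyl)-6-hydroxy-4-methoxybenzoate F4.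
- Casnati–Skattebøl ortho-formylation (MgCl2, Et3N, paraformaldehyde, MeCN, reflux) should give allyl 6-(dimethoxymethyl)-3-formyl-2-hydroxy-4-methoxybenzoate F5.
- NaBH4 at 0 °C would reduce the new aldehyde to allyl 6-(dimethoxymethyl)-2-hydroxy-3-(hydroxymethyl)-4-methoxybenzoate F6.
- Dilute HCl in THF would hydrolyse the acetal, which comes back to the route at 12.

Step 2. The most likely failure is loss of the dimethyl acetal under the hydrogen chloride released, together with oligomerisation of 3 through its ketene. Fallback: setting out from 2, soft enolisation with MgCl2 and pyridine and C-acylation with methyl 3-chloro-3-oxopropanoate should give 1-allyl 5-methyl 2-(2,2-dimethoxyacetyl)-3-oxopentanedioate F7. Lactonisation of its enol onto the methyl ester with DBU in warm toluene comes back to the route at 4, with no free acid at any stage.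

Step 9. The most likely failure is self-condensation of the activated benzylic position with the ring B phenol of a second molecule, or with a carbon nucleophile through the o-quinone methide, if the hindered carboxylate is a slow trap. Fallback: setting out from 12, the phenol is masked before the benzylic carbon is activated.
- Allyl bromide and K2CO3 in DMF should give allyl 6-formyl-3-(hydroxymethyl)-4-methoxy-2-(prop-2-en-1-yloxy)benzoate F8.
- PBr3 in CH2Cl2 at 0 °C should give allyl 3-(bromomethyl)-6-formyl-4-methoxy-2-(prop-2-en-1-yloxy)benzoate F9.
- Alkylation of the caesium salt of 15 (Cs2CO3, DMF, rt) should give allyl 6-formyl-3-{[(2-hydroxy-4-methoxy-3,6-dimethylbenzoyl)oxy]methyl}-4-methoxy-2-(prop-2-en-1-yloxy)benzoate F10.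
- Pd(PPh3)4 with p-TolSO2H would remove the allyl ether and the allyl ester together, which comes back to the route at 18.

**Further compounds**

F0 | step 11 | none | none
F1 | step 4 | allyl 6-(dimethoxymethyl)-4-[(2,2-dimethylpropanoyl)oxy]-2-oxo-2H-pyran-5-carboxylate | CC(C)(C)C(=O)OC1=CC(=O)OC(C(OC)OC)=C1C(=O)OCC=C
F2 | step 4 | allyl 2-(dimethoxymethyl)-6-[(2,2-dimethylpropanoyl)oxy]-4-methoxybenzoate | CC(C)(C)C(=O)Oc1cc(OC)cc(C(OC)OC)c1C(=O)OCC=C
F3 | step 4 | allyl 2-[(2,2-dimethylpropanoyl)oxy]-6-formyl-4-methoxybenzoate | CC(C)(C)C(=O)Oc1cc(OC)cc(C=O)c1C(=O)OCC=C
F4 | step 6 | allyl 2-(dimethoxymethyl)-6-hydroxy-4-methoxybenzoate | COC(OC)c1cc(OC)cc(O)c1C(=O)OCC=C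
F5 | step 6 | allyl 6-(dimethoxymethyl)-3-formyl-2-hydroxy-4-methoxybenzoate | COC(OC)c1cc(OC)c(C=O)c(O)c1C(=O)OCC=C
F6 | step 6 | allyl 6-(dimethoxymethyl)-2-hydroxy-3-(hydroxymethyl)-4-methoxybenzoate | COC(OC)c1cc(OC)c(CO)c(O)c1C(=O)OCC=C
F7 | step 2 | 1-allyl 5-methyl 2-(2,2-dimethoxyacetyl)-3-oxopentanedioate | COC(OC)C(=O)C(C(=O)OCC=C)C(=O)CC(=O)OC
F8 | step 9 | allyl 6-formyl-3-(hydroxymethyl)-4-methoxy-2-(prop-2-en-1-yloxy)benzoate | C=CCOc1c(CO)c(OC)cc(C=O)c1C(=O)OCC=C
F9 | step 9 | allyl 3-(bromomethyl)-6-formyl-4-methoxy-2-(prop-2-en-1-yloxy)benzoate | C=CCOc1c(CBr)c(OC)cc(C=O)c1C(=O)OCC=C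
F10 | step 9 | allyl 6-formyl-3-{[(2-hydroxy-4-methoxy-3,6-dimethylbenzoyl)oxy]methyl}-4-methoxy-2-(prop-2-en-1-yloxy)benzoate | COc1cc(C)c(C(=O)OCc2c(OC)cc(C=O)c(C(=O)OCC=C)c2OCC=C)c(O)c1C
A1 | alternative 1 | 5,7-dimethoxy-6-methylisobenzofuran-1(3H)-one | COc1cc2c(c(OC)c1C)C(=O)OC2
A2 | alternative 1 | 2,4-dimethoxy-3-methylbenzoic acid | COc1ccc(C(=O)O)c(OC)c1C
A3 | alternative 1 | dibromomethane | BrCBr
A4 | alternative 2 | 5-(dimethoxymethyl)-7-hydroxy-2,2-dimethyl-4H-1,3-benzodioxin-4-one | COC(OC)c1cc(O)cc2c1C(=O)OC(C)(C)O2
A5 | alternative 2 | 6-(5,5-dimethoxy-2,4-dioxopentyl)-2,2-dimethyl-4H-1,3-dioxin-4-one | COC(OC)C(=O)CC(=O)CC1=CC(=O)OC(C)(C)O1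
A6 | alternative 3 | allyl 3-{[tert-butyl(dimethyl)silyl]oxymethyl}-6-(diethoxymethyl)-2-hydroxy-4-methoxybenzoate | CCOC(OCC)c1cc(OC)c(CO[Si](C)(C)C(C)(C)C)c(O)c1C(=O)OCC=C
A7 | alternative 3 | 1,1-bis(trimethylsilyloxy)-2-{[tert-butyl(dimethyl)silyl]oxymethyl}-3-methoxybuta-1,3-diene | C=C(OC)C(CO[Si](C)(C)C(C)(C)C)=C(O[Si](C)(C)C)O[Si](C)(C)C
A8 | alternative 3 | allyl 4,4-diethoxybut-2-ynoate | CCOC(OCC)C#CC(=O)OCC=C
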